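Numbering (labdane): decalin C1–C10 with C17 on C8, chain C11–C12, lactone ring C13–C14–C15(=O)–O–C16; O13 is the hydroxyl oxygen on C13.
Cuts, in retrosynthetic order: C7=O, the C8=C9 position and the C6 configuration go back to the 6α-ol and 8(17)-ene of (+)-larixol. The lactone C15=O goes back to a C15,C16-diol, and C16–O to a C16–CO2H helper. The C13–C16 bond and the O13–acyl bond of a β-lactone are then cut together. Last, C14–C15 is cut to the C13 methyl ketone and the formaldehyde acetal of glycolic acid.
Forward: rings A and B come with larixol. Its side chain is trimmed to the methyl ketone and regrown to the open-chain keto acid C13(=O)–C14–C15–O–C16–CO2H. One cascade then closes the oxolane ring (C13, C14, C15, O, C16) and a temporary β-lactone (C13, C16, acyl C, O13). The lactone carbonyl and the ring B oxidation follow.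
Enabling feature: C16 lies 1,5 to the C13 carbonyl carbon through O, C15 and C14. A carboxyl group parked on C16 therefore makes it an enolate carbon within five-ring reach, and afterwards captures O13 in a four-membered ring. That capture makes the otherwise reversible aldol addition to a dialkyl ketone irreversible.
Helpers and their removal: silyl groups (step 4), β-lactone (step 6), C16 carboxyl (lost as CO2, step 7), ether oxidation level at C15 (raised in step 8).
Stereochemistry: C5 and C10 come from larixol, C13 from the chiral isothiourea catalyst, C6 from α-face hydride delivery to the 6-ketone. The centres at C7, C8, C9 and C16 met on the way are erased.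

Key step: step 5

Assumptions: (+)-larixol (from larch oleoresin) is taken as a commercial starting material; the (R)-isothiourea is assumed to give the 13S aldolate by analogy with simple keto acids, and its enantiomer would be used if the sense is opposite.

Step 1
Reactants: 1 (+)-larixol
Product: 2 6α-hydroxy-14,15-dinorlabd-8(17)-en-13-one
Conditions: KMnO4, BnEt3NCl, CH2Cl2, 0 °C to rt
Reagents that add atoms: none
Why: Oxidative alkene cleavage (permanganate dihydroxylation, then glycol and α-ketol cleavage) should trim the vinyl carbinol to the C13 methyl ketone, because the monosubstituted C14=C15 alkene beside the coordinating tertiary hydroxyl is attacked before the shielded exocyclic C8=C17 alkene, and no retained stereocentre is touched.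

Step 2
Reactants: 2 6α-hydroxy-14,15-dinorlabd-8(17)-en-13-one
Product: 3 terminal trimethylsilyl enol ether of 2 bearing a 6α-OSiMe3 group
Conditions: LiN(iPr)2 (2.3 equiv), Me3SiCl (2.5 equiv), THF, −78 °C
Reagents that add atoms: chlorotrimethylsilane C[Si](C)(C)Cl
Why: Kinetic deprotonation with a hindered lithium amide followed by O-silylation (silyl enol ether formation) should occur at the methyl group rather than at C12, and the C6 alkoxide is silylated in the same operation.

Step 3
Reactants: 4 glycolic acid; 5 paraformaldehyde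
Product: 6 1,3-dioxolan-4-one
Conditions: TsOH·H2O (cat.), toluene, reflux, Dean–Stark trap
Reagents that add atoms: none
Why: Acid-catalysed acetalisation of formaldehyde by the hydroxyl and carboxyl groups of glycolic acid should close the five-membered acylal once water is removed azeotropically.

Step 4
Reactants: 3 terminal trimethylsilyl enol ether; 6 1,3-dioxolan-4-one
Product: 8 keto acid (6α-OH; 8(17)-ene; chain C13(=O)-C14H2-C15H2-O-C16H2-CO2H), via bis(trimethylsilyl) adduct 7 (not isolated)
Conditions: Me3SiOTf (0.1 equiv), CH2Cl2, −78 °C; then aq. citric acid, THF, rt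
Reagents that add atoms: none
Why: Mukaiyama aldol-type alkylation of a silyl enol ether by an acetal: the silyl triflate should open the acylal to the oxocarbenium ion CH2=O+–CH2CO2SiMe3, which the terminal enol carbon attacks to form C14–C15, and mild acid then removes both silyl groups.

Step 5
Reactants: 8 keto acid
Product: 9 cis-fused oxolane β-lactone (13S; O13 tied to the acyl carbon on C16; 6α-OH; 8(17)-ene)
Conditions: TsCl (1.3 equiv), LiCl (1 equiv), iPr2NEt (4 equiv), (R)-2-phenyl-3,4-dihydro-2H-pyrimido[2,1-b]benzothiazole (20 mol %), CH2Cl2, rt, slow addition of 8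
Reagents that add atoms: none
Why: TsCl converts the acid into a mixed anhydride, the chiral isothiourea displaces tosylate to give an acylammonium salt, iPr2NEt removes the now acidic C16–H to give the ammonium enolate, C16 attacks the C13 ketone, and the C13 alkoxide expels the catalyst from the acyl carbon. The closest known reaction type is the nucleophile-catalysed aldol-lactonisation of keto acids, including oxygen-tethered ones that give oxolane-fused β-lactones. The oxolane ring (C13, C14, C15, O, C16) closes by a 5-(enolexo)-exo-trig aldol addition that forms C13–C16, and the β-lactone (C13, C16, acyl C, O13) closes by a 4-exo-trig acyl substitution. C13 is set by the catalyst, whose phenyl-bearing stereocentre shields one face of the planar enolate so that the ketone is met on a single face while the remote decalin centres have no say; C16 follows from C13 because a bicyclo[3.2.0] ring fusion can only be cis, and it is erased in step 7. The step needs the aldol addition to outrun β-elimination of glycolate from the β-alkoxy ketone and acylation or sulfonylation of the C6 hydroxyl. The first is secured by five-ring proximity, LiCl activation of the ketone and the irreversible lactone capture under a weak amine base; the second by the equatorial (4α) methyl group on C4, peri to the equatorial C6–OH, and by slow addition at high dilution.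

Step 6
Reactants: 9 cis-fused oxolane β-lactone
Product: 10 (13S)-13-hydroxy oxolane-16-carboxylic acid (OH and CO2H cis; 6α-OH; 8(17)-ene)
Conditions: LiOH, THF/H2O, 0 °C; then 1 M HCl
Reagents that add atoms: lithium hydroxide [Li+].[OH-]
Why: Saponification by acyl–oxygen cleavage: ring strain makes the β-lactone carbonyl the only acyl group attacked by hydroxide at 0 °C, and the tertiary C13–O bond is not broken, so C13 keeps its configuration.

Step 7
Reactants: 10 (13S)-13-hydroxy oxolane-16-carboxylic acid
Product: 12 (13S)-tetraol (6α-OH; 13-OH; C15H2OH; C16H2OH; 8(17)-ene), via acetoxy oxolane 11 (not isolated)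
Conditions: Pb(OAc)4, CH2Cl2, 0 °C to rt; then MeOH, NaBH4, 0 °C
Reagents that add atoms: lead tetraacetate CC(=O)O[Pb](OC(C)=O)(OC(C)=O)OC(C)=O
Why: Oxidative decarboxylation with tetravalent lead followed by borohydride reduction: the C16 radical left on loss of CO2 is α to the ring oxygen and should be oxidised at once to an oxocarbenium ion that acetate traps, and methanolic borohydride then frees the lactol, whose open hydroxy aldehyde form is reduced to the C15,C16-diol without touching C13.

Step 8
Reactants: 12 (13S)-tetraol
Product: 14 (13S)-13-hydroxy-6-oxolabd-8(17)-en-15,16-olide, via hydroxy lactone 13 (not isolated)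
Conditions: 2,2,6,6-tetramethylpiperidine-1-oxyl (10 mol %), PhI(OAc)2 (2.2 equiv), CH2Cl2, rt; then Dess–Martin periodinane (1,1,1-triacetoxy-1,1-dihydro-1,2-benziodoxol-3(1H)-one, 1.5 equiv), rt
Reagents that add atoms: none
Why: Oxoammonium-mediated oxidative lactonisation followed by Dess–Martin oxidation: the bulky oxoammonium salt should oxidise the unhindered C15 primary alcohol first, the aldehyde is caught by the neopentyl C16 hydroxyl as a lactol that is oxidised to the 15,16-olide, and the periodinane then converts the shielded C6 alcohol into the ketone.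

Step 9
Reactants: 14 (13S)-13-hydroxy-6-oxolabd-8(17)-en-15,16-olide
Product: 15 (13S)-6β,13-dihydroxylabd-8(17)-en-15,16-olide
Conditions: NaBH4, CeCl3·7H2O, MeOH, −20 °C
Reagents that add atoms: none
Why: Cerium-assisted borohydride reduction (Luche conditions): the β face of C6 is closed by the axial methyl groups on C4 and C10, so hydride should arrive from the α face and give the axial 6β-alcohol, while the γ-lactone is inert at low temperature.

Step 10
Reactants: 15 (13S)-6β,13-dihydroxylabd-8(17)-en-15,16-olide
Product: 16 (13S)-6β,7α,13-trihydroxylabd-8(17)-en-15,16-olide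
Conditions: SeO2 (0.3 equiv), t-BuOOH, CH2Cl2, rt
Reagents that add atoms: tert-butyl hydroperoxide CC(C)(C)OO
Why: Selenium dioxide allylic hydroxylation (ene reaction, then [2,3]-sigmatropic shift): of the allylic positions of the 8(17)-alkene the C7 methylene should react in preference to the tertiary C9–H, and delivery on the open α face should give the axial 7α-alcohol, a centre that is erased in step 11.

Step 11
Reactants: 16 (13S)-6β,7α,13-trihydroxylabd-8(17)-en-15,16-olide
Product: 18 target (13S)-6β,13-dihydroxy-7-oxolabd-8-en-15,16-olide, via exocyclic enone 17 (not isolated)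
Conditions: MnO2, CH2Cl2, rt; filter; then RhCl3·3H2O (5 mol %), EtOH, 60 °C
Reagents that add atoms: none
Why: Chemoselective MnO2 oxidation of an allylic alcohol followed by rhodium hydride alkene isomerisation: only the allylic C7 hydroxyl should be oxidised, and reversible hydrometallation then moves the exocyclic alkene into the tetrasubstituted C8=C9 position conjugated with C7=O, the thermodynamic sink, under non-basic conditions that should leave C6 untouched.

Compound list
1 | (+)-larixol, (6α,13S)-labda-8(17),14-diene-6,13-diol | C=C1C[C@H](O)[C@H]2C(C)(C)CCC[C@]2(C)[C@H]1CC[C@](C)(O)C=C | starting material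
2 | 6α-hydroxy-14,15-dinorlabd-8(17)-en-13-one (5α-H, 9α-H, 10β-CH3) | C=C1C[C@H](O)[C@H]2C(C)(C)CCC[C@]2(C)[C@H]1CCC(C)=O | intermediate
3 | terminal trimethylsilyl enol ether of 2, 6α-OSiMe3 | C=C1C[C@H](O[Si](C)(C)C)[C@H]2C(C)(C)CCC[C@]2(C)[C@H]1CCC(=C)O[Si](C)(C)C | intermediate
4 | glycolic acid | OCC(=O)O | starting material
5 | paraformaldehyde (written as formaldehyde) | C=O | starting material
6 | 1,3-dioxolan-4-one | O=C1COCO1 | intermediate
7 | trimethylsilyl ester of 8 with 6α-OSiMe3 | C=C1C[C@H](O[Si](C)(C)C)[C@H]2C(C)(C)CCC[C@]2(C)[C@H]1CCC(=O)CCOCC(=O)O[Si](C)(C)C | intermediate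
8 | keto acid, chain C13(=O)–C14H2–C15H2–O–C16H2–CO2H, 6α-OH, 8(17)-ene | C=C1C[C@H](O)[C@H]2C(C)(C)CCC[C@]2(C)[C@H]1CCC(=O)CCOCC(=O)O | intermediate
9 | cis-fused oxolane β-lactone, 13S, C12 and H16 on the same face | C=C1C[C@H](O)[C@H]2C(C)(C)CCC[C@]2(C)[C@H]1CC[C@]12CCO[C@H]1C(=O)O2 | intermediate
10 | (13S)-13-hydroxy oxolane-16-carboxylic acid, OH and CO2H cis | C=C1C[C@H](O)[C@H]2C(C)(C)CCC[C@]2(C)[C@H]1CC[C@]1(O)CCO[C@H]1C(=O)O | intermediate
11 | (13S)-16-acetoxy oxolan-13-ol, C16 epimers | C=C1C[C@H](O)[C@H]2C(C)(C)CCC[C@]2(C)[C@H]1CC[C@]1(O)CCOC1OC(C)=O | intermediate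
12 | (13S)-labd-8(17)-ene-6α,13,15,16-tetraol | C=C1C[C@H](O)[C@H]2C(C)(C)CCC[C@]2(C)[C@H]1CC[C@@](O)(CO)CCO | intermediate
13 | (13S)-6α,13-dihydroxylabd-8(17)-en-15,16-olide | C=C1C[C@H](O)[C@H]2C(C)(C)CCC[C@]2(C)[C@H]1CC[C@]1(O)CC(=O)OC1 | intermediate
14 | (13S)-13-hydroxy-6-oxolabd-8(17)-en-15,16-olide | C=C1CC(=O)[C@H]2C(C)(C)CCC[C@]2(C)[C@H]1CC[C@]1(O)CC(=O)OC1 | intermediate
15 | (13S)-6β,13-dihydroxylabd-8(17)-en-15,16-olide | C=C1C[C@@H](O)[C@H]2C(C)(C)CCC[C@]2(C)[C@H]1CC[C@]1(O)CC(=O)OC1 | intermediate
16 | (13S)-6β,7α,13-trihydroxylabd-8(17)-en-15,16-olide | C=C1[C@H](O)[C@@H](O)[C@H]2C(C)(C)CCC[C@]2(C)[C@H]1CC[C@]1(O)CC(=O)OC1 | intermediate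
17 | (13S)-6β,13-dihydroxy-7-oxolabd-8(17)-en-15,16-olide | C=C1C(=O)[C@@H](O)[C@H]2C(C)(C)CCC[C@]2(C)[C@H]1CC[C@]1(O)CC(=O)OC1 | intermediate
18 | (13S)-6β,13-dihydroxy-7-oxolabd-8-en-15,16-olide | CC1=C(CC[C@@]2(O)COC(=O)C2)[C@@]2(C)CCCC(C)(C)[C@@H]2[C@H](O)C1=O | target

Total step count: 11. Longest linear sequence: 10 (steps 1, 2 and 4–11 from larixol).

Steps most likely to fail

Step 5. The β-alkoxy ketone may lose glycolate by β-elimination before the aldol addition, or the catalyst may discriminate the two ketone faces poorly.
The fallback replaces acylammonium enolate activation by enamine activation of an aldehyde. It sets out from 3 and comes back at 11.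
- Compound 3 is alkylated with 1,3-dioxolane under Me3SiOTf catalysis, and mild acid work-up gives the hydroxyethyl ether F1.
- The primary alcohol is oxidised selectively with 2,2,6,6-tetramethylpiperidine-1-oxyl and PhI(OAc)2 to the keto aldehyde F2.
- A proline-catalysed 5-enolexo aldol addition (proline enantiomer chosen for 13S) closes the same C13–C16 bond and gives the hydroxy aldehyde F3.
- Pinnick oxidation (NaClO2, NaH2PO4, 2-methyl-2-butene) gives the acid F4 as a C16 epimer mixture.
- F4 enters the Pb(OAc)4 decarboxylation of step 7 and gives 11.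

Step 7. The C16 oxocarbenium ion may suffer a 1,2-shift of a C13 substituent, or the C13–C16 bond may fragment through an alkoxy radical at O13.
The fallback removes the carboxyl carbon by a nitrogen route. It sets out from 10 and comes back at 12.
- (PhO)2P(O)N3 and Et3N convert 10 into the acyl azide F5.
- Curtius rearrangement in warm toluene gives an isocyanate that the C13 hydroxyl captures as the cyclic carbamate F6.
- Aqueous LiOH opens F6 to a C16 hemiaminal that loses ammonia, and NaBH4 added to the same flask reduces the hydroxy aldehyde to 12.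

Step 11. The exocyclic enone may dimerise, or C6 may epimerise through the enediol during the alkene migration.
The fallback brings the alkene into the ring before C7 is oxidised. It sets out from 14 and comes back at 18.
- A catalytic amine base (1,8-diazabicyclo[5.4.0]undec-7-ene, CH2Cl2, 0 °C) conjugates 14 to the 7-en-6-one F7.
- Luche reduction from the α face gives the 6β-allylic alcohol F8.
- A Schenck ene reaction with singlet oxygen (O2, 5,10,15,20-tetraphenylporphyrin, light) on the α face abstracts the axial H9 and gives the 7α-hydroperoxide F9.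
- PPh3 reduces F9 to the 8-ene-6β,7α-diol F10.
- MnO2 oxidises the allylic C7 hydroxyl of F10 to give 18 directly.

Further compounds
F1 | step 5 | hydroxyethyl ether, chain C13(=O)–C14H2–C15H2–O–CH2CH2OH, 6α-OH, 8(17)-ene | C=C1C[C@H](O)[C@H]2C(C)(C)CCC[C@]2(C)[C@H]1CCC(=O)CCOCCO
F2 | step 5 | keto aldehyde, chain C13(=O)–C14H2–C15H2–O–C16H2–CHO | C=C1C[C@H](O)[C@H]2C(C)(C)CCC[C@]2(C)[C@H]1CCC(=O)CCOCC=O
F3 | step 5 | (13S)-13-hydroxy oxolane-16-carbaldehyde, C16 epimers | C=C1C[C@H](O)[C@H]2C(C)(C)CCC[C@]2(C)[C@H]1CC[C@]1(O)CCOC1C=O
F4 | step 5 | (13S)-13-hydroxy oxolane-16-carboxylic acid, C16 epimers | C=C1C[C@H](O)[C@H]2C(C)(C)CCC[C@]2(C)[C@H]1CC[C@]1(O)CCOC1C(=O)O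
F5 | step 7 | acyl azide of 10 | C=C1C[C@H](O)[C@H]2C(C)(C)CCC[C@]2(C)[C@H]1CC[C@]1(O)CCO[C@H]1C(=O)N=[N+]=[N-]
F6 | step 7 | cis-fused cyclic carbamate O13–C(=O)–NH–C16 | C=C1C[C@H](O)[C@H]2C(C)(C)CCC[C@]2(C)[C@H]1CC[C@]12CCO[C@H]1NC(=O)O2
F7 | step 11 | (13S)-13-hydroxy-6-oxolabd-7-en-15,16-olide | CC1=CC(=O)[C@H]2C(C)(C)CCC[C@]2(C)[C@H]1CC[C@]1(O)CC(=O)OC1
F8 | step 11 | (13S)-6β,13-dihydroxylabd-7-en-15,16-olide | CC1=C[C@@H](O)[C@H]2C(C)(C)CCC[C@]2(C)[C@H]1CC[C@]1(O)CC(=O)OC1
F9 | step 11 | (13S)-7α-hydroperoxy-6β,13-dihydroxylabd-8-en-15,16-olide | CC1=C(CC[C@@]2(O)COC(=O)C2)[C@@]2(C)CCCC(C)(C)[C@@H]2[C@H](O)[C@H]1OO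
F10 | step 11 | (13S)-6β,7α,13-trihydroxylabd-8-en-15,16-olide | CC1=C(CC[C@@]2(O)COC(=O)C2)[C@@]2(C)CCCC(C)(C)[C@@H]2[C@H](O)[C@H]1O
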